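If you want this flask's solution at 25 min, don't follow it minute by minute; reckon just its small shortfall from saturation.

all flasks: solid substrate 0.40 M; gas 170 mM (held)

| run | second substrate | remark | time |
|---|---|---|---|
| Friday's | 0.50 equiv | run made earlier |  |
| Saturday's | 2 equiv | run made earlier |  |
| flask | 1.00 equiv |  | 25 min |

| run | time / min | target / % | starting material / % |
|---|---|---|---|
| Friday's | 1.50 | 0 | 15 |
| Friday's | 2.50 | 1 | 18 |
| Friday's | 4.00 | 0 | 21 |
| Friday's | 6.00 | 0 | 27 |
| Friday's | 8.00 | 2 | 31 |
| Friday's | 12.0 | 1 | 35 |
| Friday's | 20.0 | 10 | 40 |
| Saturday's | 1.00 | 2 | 10 |
| Saturday's | 3.00 | 2 | 18 |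
| Saturday's | 6.00 | 0 | 31 |
| Saturday's | 8.00 | 0 | 35 |
| Saturday's | 12.0 | 3 | 33 |
| Saturday's | 15.0 | 8 | 37 |
| Saturday's | 20.0 | 8 | 37 |

(scatter of a reading: 2 percentage points)

- solid substrate is a solid; its amount is given per volume of the solution
- at the start none of partner is dissolved
- on the list of suspects stand: starting material + partner <-> target; second substrate + partner <-> second product; solid substrate <-> starting material; gas <-> partner
- at the start none of the solid substrate is in solution
- starting material means what is dissolved; the solid is not counted in it

* how much target there is at 25 min, in percent of the solid substrate charged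
* concentration of starting material in solution at 25 min, in percent of saturation

Read saturation, S, from Friday's last starting material, 40.0 % of the charge. The two runs' mean at 6.00 min then gives a dissolving constant k of 0.215 /min. Once dissolving balances a draw r by target (quasi-steady state), the solution stands below saturation by the fraction r/(kS).

Now take two extreme flasks. With no draw, the solution stands at 100 % of saturation. With the steep stretch between 12.0 min and 20.0 min, r is 0.00875 /min of the charge, and it stands at 89.8 %.

That stretch rests on readings with a scatter of 2 percentage points, so my reckoning uses the mean draw since the start. Target averages 9.00 % at 20.0 min, so r is 0.00450 /min, less than the steep value. The standing deficit is then 5.23 %, which puts the flask at 94.8 % of saturation, and target runs on to 11.2 %.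

The forecast says 15 % target and 95 % of saturation, holding that “dissolution replaces this with only a small deficit”. It agrees on saturation but stands above my target.

The flask gives 10.3 % target and 94.9 % of saturation.

    starting material + partner ⇌ target (K = 5.28 /M, k = 0.844 /M/min)
    second substrate + partner ⇌ second product (K = 2.70 /M, k = 0.0225 /M/min)
    solid substrate ⇌ starting material, rate k3*(cs3 - [starting material]) while solid is left; crystals form when [starting material] > cs3 (solubility = 0.160 M, k = 0.227 /min)
    gas ⇌ partner, rate k4*(csat - [partner]) (kL = 0.0345 /min)

At 25 min, starting material is still made 1.17 times as fast as it is used up. The flask's own mean draw gives a deficit of 4.79 %. Left until 250 min, the flask holds 33.5 % target and 39.9 % of the charge as starting material, a deficit of 0.240 %. Read through r/(kS), that deficit is a present draw of 2.06 × 10⁻⁴ /min, less than that flask's mean draw of 0.00134 /min.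

The earlier runs and the new flask come from a simulation on assumed constants; scatter was added.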